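Assumption: the target, 3,6-dibromo-2-(2,4-dibromophenoxy)phenol, has no stereocentre, so no stereocontrol is needed; both starting materials are taken as catalogue compounds.

**Retrosynthetic overview**
- Diaryl ether C–O bond: 2,4-dibromophenol (1) plus 3,6-dibromo-2-fluorobenzaldehyde (2) give aldehyde 3 by SNAr at the fluorine ortho to CHO.
- Phenol OH: the CHO of 3 is exchanged for OH by Baeyer–Villiger oxidation to formate 4, then cleavage to target 5.
- No ring is formed; both benzene rings and all four bromines are bought in place.

**Route**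

Step 1
Reactants: 1 2,4-dibromophenol; 2 3,6-dibromo-2-fluorobenzaldehyde
Product: 3 3,6-dibromo-2-(2,4-dibromophenoxy)benzaldehyde
Conditions: K2CO3 (1.5 equiv), DMF, 90 °C, N2
Reagents that add atoms: none
Why: SNAr (addition–elimination) of the phenoxide at the C–F carbon, whose Meisenheimer intermediate is stabilised by the ortho formyl group; fluoride leaves far faster than the bromide at C6, and no stereocentre is formed.

Step 2
Reactants: 3 3,6-dibromo-2-(2,4-dibromophenoxy)benzaldehyde
Product: 5 3,6-dibromo-2-(2,4-dibromophenoxy)phenol, via 3,6-dibromo-2-(2,4-dibromophenoxy)phenyl formate 4 (not isolated)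
Conditions: mCPBA (1.6 equiv), CH2Cl2, 0 → 40 °C; then MeOH, conc. HCl (cat.), rt; aq. Na2S2O3 work-up
Reagents that add atoms: mCPBA, O=C(OO)c1cccc(Cl)c1
Why: Baeyer–Villiger (Dakin-type) oxidation in which the aryl group, assisted by the ortho aryloxy donor, migrates to oxygen to give the aryl formate, which acid-catalysed methanolysis cleaves to the phenol; aryl bromides and the diaryl ether are inert to peracid, and no stereocentre is involved.

**Compound list**
1 | 2,4-dibromophenol | Oc1ccc(Br)cc1Br | starting material
2 | 3,6-dibromo-2-fluorobenzaldehyde | O=Cc1c(Br)ccc(Br)c1F | starting material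
3 | 3,6-dibromo-2-(2,4-dibromophenoxy)benzaldehyde | O=Cc1c(Br)ccc(Br)c1Oc1ccc(Br)cc1Br | intermediate
4 | 3,6-dibromo-2-(2,4-dibromophenoxy)phenyl formate | O=COc1c(Br)ccc(Br)c1Oc1ccc(Br)cc1Br | intermediate
5 | 3,6-dibromo-2-(2,4-dibromophenoxy)phenol | Oc1c(Br)ccc(Br)c1Oc1ccc(Br)cc1Br | target

**Totals**
Total step count: 2. Longest linear sequence: 2.

**Steps most likely to fail**
The route has only two steps, so both are ranked and there is no third.

Most at risk, step 2: the ring carries two bromines and only a weak aryloxy donor, so hydride migration could compete and give the benzoic acid instead of the formate. The fallback sets out from 3 and removes hydride migration by going through the methyl ketone. Addition of MeMgBr (THF, −20 °C, no Br/Mg exchange) gives racemic 1-[3,6-dibromo-2-(2,4-dibromophenoxy)phenyl]ethan-1-ol F1. Dess–Martin oxidation gives 1-[3,6-dibromo-2-(2,4-dibromophenoxy)phenyl]ethan-1-one F2. Baeyer–Villiger oxidation with CF3CO3H (TFAA, urea·H2O2, CH2Cl2), where aryl migrates in preference to methyl, gives 3,6-dibromo-2-(2,4-dibromophenoxy)phenyl acetate F3. Methanolysis (K2CO3 cat., MeOH, rt) comes back to the route at 5.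

Second, step 1: the fluorine is flanked by CHO and Br, and 2,4-dibromophenoxide is a hindered, weak nucleophile, so the SNAr may be slow or accompanied by substitution of the C6 bromide. The fallback sets out from 2 and installs the ring-B bromines after ether formation. SNAr with unsubstituted phenol (K2CO3, DMF, 80 °C), which is a smaller and stronger nucleophile, gives 3,6-dibromo-2-phenoxybenzaldehyde F4. Electrophilic bromination (Br2, 2.1 equiv, AcOH, rt → 50 °C) goes para and then ortho to the ether oxygen on the unsubstituted ring, while the aldehyde ring is deactivated by CHO and two bromines. This comes back to the route at 3.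

**Further compounds**
F1 | step 2 | 1-[3,6-dibromo-2-(2,4-dibromophenoxy)phenyl]ethan-1-ol (racemic) | CC(O)c1c(Br)ccc(Br)c1Oc1ccc(Br)cc1Br
F2 | step 2 | 1-[3,6-dibromo-2-(2,4-dibromophenoxy)phenyl]ethan-1-one | CC(=O)c1c(Br)ccc(Br)c1Oc1ccc(Br)cc1Br
F3 | step 2 | 3,6-dibromo-2-(2,4-dibromophenoxy)phenyl acetate | CC(=O)Oc1c(Br)ccc(Br)c1Oc1ccc(Br)cc1Br
F4 | step 1 | 3,6-dibromo-2-phenoxybenzaldehyde | O=Cc1c(Br)ccc(Br)c1Oc1ccccc1
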